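**Retrosynthetic overview**
1. Kuwanon I (22) ⇐ removal of eight MOM ethers ⇐ C4-methylcyclohexene 21 ⇐ Negishi methylation of enol triflate 20 ⇐ regiodefined silyl enol ether 19.
2. Key disconnection: the C1–C2 bond of the cyclohexene, made by Lewis-acid ring expansion (stepwise, ionic formal 1,3-shift) of the 1-aroyl-2-siloxy-2-styrylcyclobutane 17; this sets C1 and C2 and leaves C6 untouched.
3. Cyclobutane 17 ⇐ enantioselective stepwise [2+2] (Mukaiyama–Michael, then aldol closure) of 2'-hydroxychalcone 10 with 2-siloxydiene 16; this sets C6.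
4. 10 ⇐ Claisen–Schmidt of prenylated resacetophenone 9 with aldehyde 6; 16 ⇐ silyl enol ether of enone 15 ⇐ Heck coupling of iodochalcone 13 with methyl vinyl ketone.
5. Ring order: all four arenes are bought as resorcinol; the cyclobutane is formed first and is then expanded to the cyclohexene.

Abbreviations: MOM = methoxymethyl; TBS = tert-butyldimethylsilyl; Tf = trifluoromethanesulfonyl; (S,S)-tBu-PyBox = 2,6-bis[(4S)-4-tert-butyl-4,5-dihydro-1,3-oxazol-2-yl]pyridine.
Cyclohexene numbering: C1 carries the aroyl group, C2 the chalcone-bearing aryl group, C3=C4 is the alkene, C6 carries the 2,4-dioxygenated phenyl group.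
Cyclobutane numbering: C1 aroyl, C2 siloxy and styryl, C3 CH2, C4 aryl.

Assumption: the (S,S)-ligand is taken to give the (4R)-cyclobutane by analogy with its known chalcone chelates; if it gives the mirror image, the (R,R)-ligand is used with no other change.

**Route**

Step 1
Reactants: 1 resorcinol; 2 acetic acid
Product: 3 1-(2,4-dihydroxyphenyl)ethan-1-one
Conditions: ZnCl2, AcOH, 140 °C
Reagents that add atoms: none
Why: Nencki (ZnCl2-mediated Friedel–Crafts) acylation of resorcinol with acetic acid goes para to one hydroxyl and ortho to the other, the classical preparation of resacetophenone.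

Step 2
Reactants: 1 resorcinol
Product: 5 2,4-dihydroxybenzaldehyde, via iminium chloride 4 (not isolated)
Conditions: POCl3, DMF, MeCN, −15 → 25 °C; then H2O, 50 °C
Reagents that add atoms: N,N-dimethylformamide (CN(C)C=O); water (O)
Why: Vilsmeier–Haack formylation attacks the most nucleophilic C4 of resorcinol and hydrolysis of the iminium salt releases the aldehyde.

Step 3
Reactants: 5 2,4-dihydroxybenzaldehyde
Product: 6 2,4-bis(methoxymethoxy)benzaldehyde
Conditions: MOMCl, iPr2NEt, CH2Cl2, 0 → 40 °C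
Reagents that add atoms: chloromethyl methyl ether (COCCl)
Why: O-alkylation of both phenols with MOMCl and Hünig base gives acetal ethers that survive the later basic aldol, Lewis-acid and palladium steps and leave under mild acid.

Step 4
Reactants: 3 1-(2,4-dihydroxyphenyl)ethan-1-one; 7 1-bromo-3-methylbut-2-ene
Product: 8 1-[2,4-dihydroxy-3-(3-methylbut-2-en-1-yl)phenyl]ethan-1-one
Conditions: KOH, H2O, 0 → 25 °C
Reagents that add atoms: none
Why: C-alkylation of the resorcinol phenoxide in water takes place at the doubly activated carbon between the two oxygens (the known direct C-prenylation of resacetophenone), and the product is separated from minor O-alkyl and C5-alkyl isomers.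

Step 5
Reactants: 8 1-[2,4-dihydroxy-3-(3-methylbut-2-en-1-yl)phenyl]ethan-1-one
Product: 9 1-[2-hydroxy-4-(methoxymethoxy)-3-(3-methylbut-2-en-1-yl)phenyl]ethan-1-one
Conditions: MOMCl, iPr2NEt, CH2Cl2, 0 °C
Reagents that add atoms: chloromethyl methyl ether (COCCl)
Why: the 4-OH is etherified selectively because the 2-OH is locked in a hydrogen bond to the ketone, which keeps the chelating phenol needed in step 12.

Step 6
Reactants: 9 1-[2-hydroxy-4-(methoxymethoxy)-3-(3-methylbut-2-en-1-yl)phenyl]ethan-1-one; 6 2,4-bis(methoxymethoxy)benzaldehyde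
Product: 10 (E)-3-[2,4-bis(methoxymethoxy)phenyl]-1-[2-hydroxy-4-(methoxymethoxy)-3-(3-methylbut-2-en-1-yl)phenyl]prop-2-en-1-one (acceptor chalcone)
Conditions: KOH, EtOH–H2O, 25 °C
Reagents that add atoms: none
Why: Claisen–Schmidt aldol condensation of the methyl ketone with the non-enolisable aldehyde gives the (E)-chalcone under thermodynamic control.

Step 7
Reactants: 3 1-(2,4-dihydroxyphenyl)ethan-1-one
Product: 11 1-(2,4-dihydroxy-3-iodophenyl)ethan-1-one
Conditions: I2, HIO3, EtOH–H2O, 25 °C
Reagents that add atoms: iodine (II); iodic acid (OI(=O)=O)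
Why: electrophilic aromatic iodination with I2/HIO3 occurs at C3 between the two hydroxyl groups, the position favoured in chelated 2,4-dihydroxyacetophenone.

Step 8
Reactants: 11 1-(2,4-dihydroxy-3-iodophenyl)ethan-1-one
Product: 12 1-[3-iodo-2,4-bis(methoxymethoxy)phenyl]ethan-1-one
Conditions: MOMCl, iPr2NEt, CH2Cl2, 40 °C
Reagents that add atoms: chloromethyl methyl ether (COCCl)
Why: with excess reagent both phenols, including the hydrogen-bonded 2-OH, become MOM ethers, so this ketone can no longer chelate the Lewis acid used in step 12.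

Step 9
Reactants: 12 1-[3-iodo-2,4-bis(methoxymethoxy)phenyl]ethan-1-one; 6 2,4-bis(methoxymethoxy)benzaldehyde
Product: 13 (E)-3-[2,4-bis(methoxymethoxy)phenyl]-1-[3-iodo-2,4-bis(methoxymethoxy)phenyl]prop-2-en-1-one
Conditions: KOH, EtOH–H2O, 25 °C
Reagents that add atoms: none
Why: a second Claisen–Schmidt condensation gives the (E)-chalcone and leaves the aryl iodide untouched.

Step 10
Reactants: 13 (E)-3-[2,4-bis(methoxymethoxy)phenyl]-1-[3-iodo-2,4-bis(methoxymethoxy)phenyl]prop-2-en-1-one; 14 but-3-en-2-one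
Product: 15 (E)-4-{3-[(E)-3-[2,4-bis(methoxymethoxy)phenyl]prop-2-enoyl]-2,6-bis(methoxymethoxy)phenyl}but-3-en-2-one
Conditions: Pd(OAc)2 (5 mol%), Bu4NCl, NaHCO3, DMF, 80 °C
Reagents that add atoms: none
Why: Mizoroki–Heck coupling (oxidative addition of the aryl iodide to zerovalent palladium, insertion of the terminal alkene, β-hydride elimination) gives the (E)-enone, the internal chalcone alkene being far less reactive than methyl vinyl ketone.

Step 11
Reactants: 15 (E)-4-{3-[(E)-3-[2,4-bis(methoxymethoxy)phenyl]prop-2-enoyl]-2,6-bis(methoxymethoxy)phenyl}but-3-en-2-one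
Product: 16 2-siloxydiene, tert-butyl{[(3E)-4-{3-[(E)-3-[2,4-bis(methoxymethoxy)phenyl]prop-2-enoyl]-2,6-bis(methoxymethoxy)phenyl}buta-1,3-dien-2-yl]oxy}dimethylsilane
Conditions: TBSOTf, Et3N, CH2Cl2, −78 → 0 °C
Reagents that add atoms: tert-butyldimethylsilyl trifluoromethanesulfonate (CC(C)(C)[Si](C)(C)OS(=O)(=O)C(F)(F)F)
Why: soft enolisation silylates the only enolisable ketone at its methyl group and gives the 2-siloxy-1,3-diene.

Step 12
Reactants: 10 acceptor chalcone; 16 2-siloxydiene
Product: 17 (1S,2R,4R)-1-aroyl-2-siloxy-2-styrylcyclobutane (full name in the list)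
Conditions: Sc(OTf)3 (10 mol%), (S,S)-tBu-PyBox (12 mol%), 4 Å MS, CH2Cl2, −78 °C
Reagents that add atoms: none
Why: Proposed new method: the trivalent scandium–PyBox complex binds only the 2-hydroxyaryl ketone of 10 as a rigid chelate, the CH2 terminus of the siloxydiene adds to the open face of the β-carbon (Mukaiyama–Michael step, which sets C4 of the cyclobutane as R), and the chelated scandium enolate, which cannot accept the silyl group, closes onto the silyloxocarbenium carbon at −78 °C (aldol step) before the slower vinylogous closure, giving the trans-cyclobutane; the closest known reactions are the Lewis-acid-catalysed [2+2] of silyl enol ethers with acrylates, scandium–PyBox Mukaiyama–Michael additions to chelating enones, and the enantioselective scandium–PyBox photocycloadditions of 2'-hydroxychalcones.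

Step 13
Reactants: 17 (1S,2R,4R)-1-aroyl-2-siloxy-2-styrylcyclobutane
Product: 19 (1S,2S,6R)-cyclohexenyl silyl enol ether (all phenols as MOM ethers), via ring-expanded phenol 18 (not isolated)
Conditions: Sc(OTf)3 (10 mol%), (S,S)-tBu-PyBox (12 mol%), 4 Å MS, CH2Cl2, −78 → 23 °C; then iPr2NEt, MOMCl, 40 °C
Reagents that add atoms: chloromethyl methyl ether (COCCl)
Why: Lewis-acid-catalysed ring expansion of a donor–acceptor 1-siloxy-1-vinylcyclobutane (a stepwise formal 1,3-shift), in which the chelated ketone drives retro-aldol cleavage of the strained C1–C2 bond to a scandium enolate and a silyloxyallyl cation that recombine at the styryl terminus, giving the six-membered silyl enol ether with the double bond fixed at C3=C4; the reversible closure places the three large groups equatorial (1,2-trans and 1,6-trans), C6 is not touched and stays under control of the same chiral catalyst, and the freed 2-OH is capped in the same flask.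

Step 14
Reactants: 19 (1S,2S,6R)-cyclohexenyl silyl enol ether
Product: 20 (3S,4S,5R)-cyclohexenyl triflate (same all-trans arrangement as 19)
Conditions: PhNTf2, CsF, DME, 23 °C
Reagents that add atoms: N-phenylbis(trifluoromethanesulfonimide) (O=S(=O)(N(c1ccccc1)S(=O)(=O)C(F)(F)F)C(F)(F)F)
Why: fluoride cleaves the silyl enol ether and the resulting enolate is triflated by PhNTf2 faster than it can equilibrate, so the vinyl triflate keeps the C3=C4 position (regiospecific conversion of a silyl enol ether into an enol triflate) and no stereocentre is touched.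

Step 15
Reactants: 20 (3S,4S,5R)-cyclohexenyl triflate
Product: 21 octa-MOM Kuwanon I
Conditions: MeZnCl, Pd(PPh3)4 (5 mol%), THF, 50 °C
Reagents that add atoms: methylzinc chloride (C[Zn]Cl)
Why: Negishi coupling (oxidative addition of the vinyl triflate to zerovalent palladium, transmetalation from zinc, reductive elimination) installs the C4 methyl group without affecting the ketones, the enone, the prenyl group or the stereocentres.

Step 16
Reactants: 21 octa-MOM Kuwanon I
Product: 22 Kuwanon I
Conditions: HCl (1.25 M in MeOH), MeOH, 23 °C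
Reagents that add atoms: none
Why: acid-catalysed acetal exchange with methanol removes all eight MOM groups under conditions mild enough to spare the prenyl group and the 2'-hydroxychalcone, and the all-equatorial (1S,2S,6R) arrangement is the thermodynamic one, so the epimerisable C1 is not at risk.

**Compound list**
1 | resorcinol (benzene-1,3-diol) | Oc1cccc(O)c1 | starting material
2 | acetic acid | CC(O)=O | starting material
3 | 1-(2,4-dihydroxyphenyl)ethan-1-one | CC(=O)c1ccc(O)cc1O | intermediate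
4 | N-[(2,4-dihydroxyphenyl)methylidene]-N-methylmethanaminium chloride (iminium chloride) | C[N+](C)=Cc1ccc(O)cc1O.[Cl-] | intermediate
5 | 2,4-dihydroxybenzaldehyde | O=Cc1ccc(O)cc1O | intermediate
6 | 2,4-bis(methoxymethoxy)benzaldehyde | COCOc1ccc(C=O)c(OCOC)c1 | intermediate
7 | 1-bromo-3-methylbut-2-ene (prenyl bromide) | CC(C)=CCBr | starting material
8 | 1-[2,4-dihydroxy-3-(3-methylbut-2-en-1-yl)phenyl]ethan-1-one | CC(=O)c1ccc(O)c(CC=C(C)C)c1O | intermediate
9 | 1-[2-hydroxy-4-(methoxymethoxy)-3-(3-methylbut-2-en-1-yl)phenyl]ethan-1-one | CC(=O)c1ccc(OCOC)c(CC=C(C)C)c1O | intermediate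
10 | (E)-3-[2,4-bis(methoxymethoxy)phenyl]-1-[2-hydroxy-4-(methoxymethoxy)-3-(3-methylbut-2-en-1-yl)phenyl]prop-2-en-1-one (acceptor chalcone) | CC(C)=CCc1c(OCOC)ccc(C(=O)/C=C/c2ccc(OCOC)cc2OCOC)c1O | intermediate
11 | 1-(2,4-dihydroxy-3-iodophenyl)ethan-1-one | CC(=O)c1ccc(O)c(I)c1O | intermediate
12 | 1-[3-iodo-2,4-bis(methoxymethoxy)phenyl]ethan-1-one | CC(=O)c1ccc(OCOC)c(I)c1OCOC | intermediate
13 | (E)-3-[2,4-bis(methoxymethoxy)phenyl]-1-[3-iodo-2,4-bis(methoxymethoxy)phenyl]prop-2-en-1-one | COCOc1ccc(/C=C/C(=O)c2ccc(OCOC)c(I)c2OCOC)c(OCOC)c1 | intermediate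
14 | but-3-en-2-one (methyl vinyl ketone) | CC(=O)C=C | starting material
15 | (E)-4-{3-[(E)-3-[2,4-bis(methoxymethoxy)phenyl]prop-2-enoyl]-2,6-bis(methoxymethoxy)phenyl}but-3-en-2-one | CC(=O)/C=C/c1c(OCOC)ccc(C(=O)/C=C/c2ccc(OCOC)cc2OCOC)c1OCOC | intermediate
16 | tert-butyl{[(3E)-4-{3-[(E)-3-[2,4-bis(methoxymethoxy)phenyl]prop-2-enoyl]-2,6-bis(methoxymethoxy)phenyl}buta-1,3-dien-2-yl]oxy}dimethylsilane (2-siloxydiene) | C=C(O[Si](C)(C)C(C)(C)C)/C=C/c1c(OCOC)ccc(C(=O)/C=C/c2ccc(OCOC)cc2OCOC)c1OCOC | intermediate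
17 | {(1S,2R,4R)-4-[2,4-bis(methoxymethoxy)phenyl]-2-[(tert-butyldimethylsilyl)oxy]-2-[(E)-2-{3-[(E)-3-[2,4-bis(methoxymethoxy)phenyl]prop-2-enoyl]-2,6-bis(methoxymethoxy)phenyl}ethenyl]cyclobutyl}[2-hydroxy-4-(methoxymethoxy)-3-(3-methylbut-2-en-1-yl)phenyl]methanone (aroyl trans to the C4 aryl group and trans to the siloxy group) | CC(C)=CCc1c(OCOC)ccc(C(=O)[C@@H]2[C@](O[Si](C)(C)C(C)(C)C)(/C=C/c3c(OCOC)ccc(C(=O)/C=C/c4ccc(OCOC)cc4OCOC)c3OCOC)C[C@H]2c2ccc(OCOC)cc2OCOC)c1O | intermediate
18 | [(1S,2S,6R)-6-[2,4-bis(methoxymethoxy)phenyl]-2-{3-[(E)-3-[2,4-bis(methoxymethoxy)phenyl]prop-2-enoyl]-2,6-bis(methoxymethoxy)phenyl}-4-[(tert-butyldimethylsilyl)oxy]cyclohex-3-en-1-yl][2-hydroxy-4-(methoxymethoxy)-3-(3-methylbut-2-en-1-yl)phenyl]methanone (ring-expanded phenol, all-trans) | CC(C)=CCc1c(OCOC)ccc(C(=O)[C@@H]2[C@@H](c3c(OCOC)ccc(C(=O)/C=C/c4ccc(OCOC)cc4OCOC)c3OCOC)C=C(O[Si](C)(C)C(C)(C)C)C[C@H]2c2ccc(OCOC)cc2OCOC)c1O | intermediate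
19 | [(1S,2S,6R)-6-[2,4-bis(methoxymethoxy)phenyl]-2-{3-[(E)-3-[2,4-bis(methoxymethoxy)phenyl]prop-2-enoyl]-2,6-bis(methoxymethoxy)phenyl}-4-[(tert-butyldimethylsilyl)oxy]cyclohex-3-en-1-yl][2,4-bis(methoxymethoxy)-3-(3-methylbut-2-en-1-yl)phenyl]methanone | CC(C)=CCc1c(OCOC)ccc(C(=O)[C@@H]2[C@@H](c3c(OCOC)ccc(C(=O)/C=C/c4ccc(OCOC)cc4OCOC)c3OCOC)C=C(O[Si](C)(C)C(C)(C)C)C[C@H]2c2ccc(OCOC)cc2OCOC)c1OCOC | intermediate
20 | (3S,4S,5R)-5-[2,4-bis(methoxymethoxy)phenyl]-4-[2,4-bis(methoxymethoxy)-3-(3-methylbut-2-en-1-yl)benzoyl]-3-{3-[(E)-3-[2,4-bis(methoxymethoxy)phenyl]prop-2-enoyl]-2,6-bis(methoxymethoxy)phenyl}cyclohex-1-en-1-yl trifluoromethanesulfonate (same all-trans arrangement as 19) | CC(C)=CCc1c(OCOC)ccc(C(=O)[C@@H]2[C@@H](c3c(OCOC)ccc(C(=O)/C=C/c4ccc(OCOC)cc4OCOC)c3OCOC)C=C(OS(=O)(=O)C(F)(F)F)C[C@H]2c2ccc(OCOC)cc2OCOC)c1OCOC | intermediate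
21 | [(1S,2S,6R)-6-[2,4-bis(methoxymethoxy)phenyl]-2-{3-[(E)-3-[2,4-bis(methoxymethoxy)phenyl]prop-2-enoyl]-2,6-bis(methoxymethoxy)phenyl}-4-methylcyclohex-3-en-1-yl][2,4-bis(methoxymethoxy)-3-(3-methylbut-2-en-1-yl)phenyl]methanone (octa-MOM Kuwanon I) | CC(C)=CCc1c(OCOC)ccc(C(=O)[C@@H]2[C@@H](c3c(OCOC)ccc(C(=O)/C=C/c4ccc(OCOC)cc4OCOC)c3OCOC)C=C(C)C[C@H]2c2ccc(OCOC)cc2OCOC)c1OCOC | intermediate
22 | Kuwanon I, [(1S,2S,6R)-6-(2,4-dihydroxyphenyl)-2-{3-[(E)-3-(2,4-dihydroxyphenyl)prop-2-enoyl]-2,6-dihydroxyphenyl}-4-methylcyclohex-3-en-1-yl][2,4-dihydroxy-3-(3-methylbut-2-en-1-yl)phenyl]methanone | CC(C)=CCc1c(O)ccc(C(=O)[C@@H]2[C@@H](c3c(O)ccc(C(=O)/C=C/c4ccc(O)cc4O)c3O)C=C(C)C[C@H]2c2ccc(O)cc2O)c1O | target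

**Totals**
Total step count: 16 (the non-isolated compounds 4 and 18 are not counted as steps).
Longest linear sequence: 11 steps (1 → 3 → 11 → 12 → 13 → 15 → 16 → 17 → 19 → 20 → 21 → 22).

**The three steps most likely to fail, each with a fallback**

The first is step 12, the proposed enantioselective [2+2]. The risks are low enantioselectivity, silyl transfer to an open-chain Michael adduct, or partial direct six-ring closure. The fallback sets out from 10 and 16 and comes back to the route at 17. The cycloaddition is run without the chiral ligand, with Sc(OTf)3 alone or with EtAlCl2 in CH2Cl2 at −78 °C. This is the known Lewis-acid [2+2] of silyl enol ethers with α,β-unsaturated carbonyl compounds, and it gives racemic cyclobutane F1. The enantiomers are then separated by preparative chromatography on a chiral stationary phase. The (1S,2R,4R) enantiomer is 17.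

The second is step 13, the ring expansion. The risks are a mixture of C2 epimers or loss of the silyl enol ether once the cyclobutane has been isolated. The fallback sets out from 10 and 16, does not pass through the cyclobutane, and comes back to the route at 18. Diene 16 is added to the chiral borate formed in the flask from 10, BH3·THF, AcOH and one enantiomer of VANOL (3,3'-diphenyl-2,2'-bi-1-naphthol) in CH2Cl2 at 23 °C. This is the known enantioselective boron-mediated Diels–Alder activation of 2'-hydroxychalcones. It gives the cyclohexenyl silyl enol ether directly, and the exo isomer is separated from the endo isomer. Compound 18 is then isolated and capped with MOMCl and iPr2NEt to 19 as before. New compounds on this way: none F0.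

The third is step 4, the direct C-prenylation. The risks are a modest yield and contamination by O-prenyl, C5-prenyl and bis-prenyl products. The fallback sets out from 3 and comes back to the route at 8. The free 4-OH is etherified with 3-chloro-3-methylbut-1-yne (K2CO3, KI, CuI, acetone, 56 °C) to give 1-{2-hydroxy-4-[(2-methylbut-3-yn-2-yl)oxy]phenyl}ethan-1-one F2. Semi-hydrogenation (H2, Pd/CaCO3 poisoned with Pb(OAc)2, quinoline, EtOAc) gives 1-{2-hydroxy-4-[(2-methylbut-3-en-2-yl)oxy]phenyl}ethan-1-one F3. Heating in N,N-diethylaniline at 180 °C then brings about the aromatic Claisen rearrangement, which delivers the 3-methylbut-2-enyl group to C3 and gives 8.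

Further compounds
F1 | step 12 | racemic 17, the 1:1 mixture of the (1S,2R,4R) compound and its mirror image | CC(C)=CCc1c(OCOC)ccc(C(=O)C2C(O[Si](C)(C)C(C)(C)C)(/C=C/c3c(OCOC)ccc(C(=O)/C=C/c4ccc(OCOC)cc4OCOC)c3OCOC)CC2c2ccc(OCOC)cc2OCOC)c1O
F0 | step 13 | none | none
F2 | step 4 | 1-{2-hydroxy-4-[(2-methylbut-3-yn-2-yl)oxy]phenyl}ethan-1-one | CC(=O)c1ccc(OC(C)(C)C#C)cc1O
F3 | step 4 | 1-{2-hydroxy-4-[(2-methylbut-3-en-2-yl)oxy]phenyl}ethan-1-one | CC(=O)c1ccc(OC(C)(C)C=C)cc1O
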